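1. In a one-step world with a rate first order in substrate and free of catalyst, every charge of substrate would lose the same fraction per hour, and with a rate first order in catalyst as well, a larger charge at equal mol% would lose a fraction larger by the factor on the charge. I tested these two cases by dividing the south run by the north-east run at the same hour, so that time dropped out. At 2.50 h this gave 1.10, although the south run held 1.57 times the substrate and, at equal mol%, that factor more catalyst too.

common to all: free catalyst 0.45 mol%; added ligand 0.99 mM
- north-east: substrate 0.070 M; run made earlier
- south: substrate 0.11 M; run made earlier
- flask: substrate 0.050 M

| run | time / h | product / % |
|---|---|---|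
| north-east | 0.500 | 9.7 |
| north-east | 1.00 | 16.2 |
| north-east | 1.33 | 21.5 |
| north-east | 2.00 | 30.1 |
| north-east | 2.50 | 37.4 |
| south | 0.500 | 9.5 |
| south | 1.00 | 18.3 |
| south | 1.33 | 24.6 |
| south | 2.00 | 33.2 |
| south | 2.50 | 41.2 |

(readings scatter by 0.5 percentage points)

- the numbers in the tables scatter by 0.5 percentage points (one standard deviation)
- what may be going on: substrate + free catalyst -> catalyst intermediate; catalyst intermediate -> free catalyst + product; free catalyst + added ligand <-> idle complex

* factor on the rate of making product when 10% of the substrate are converted if free catalyst is charged twice over
* factor on the rate when 10% of the substrate are converted if free catalyst is charged at 0.1 mol% instead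

2. First instants: in the flask, each free catalyst is charged with 222 substrate and 4.40 added ligand, so it has two partners to meet.

3. Middle: the first readings stand near 10%. There I read a rate per catalyst charged of 43.1 h⁻¹ in the north-east run and 42.2 h⁻¹ in the south run. The two readings differ by 0.2 percentage points, less than the scatter.

4. So I carried the load factor, new catalyst charge over old, 0.222 for the lower charge. My rule: the rate changes by this factor while the working share of the catalyst holds, and a given conversion arrives later by its inverse, here 4.50 times. What is about to matter is anything in the flask that runs by the hour and not by the conversion, such as added ligand binding.

5. End: the readings run to 41.2%, past the conversion asked about, so I needed just the early flask.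

6. I committed to 2 and 0.222. The forecast said 2.05 and 0.215, holding that “Rate should then be almost proportional to total catalyst”.

7. The simulation gave 2.26 and 0.203, and the forecast held within its margins.

    substrate + free catalyst → catalyst intermediate (k = 88.6 M⁻¹ min⁻¹)
    catalyst intermediate → free catalyst + product (k = 0.855 min⁻¹)
    free catalyst + added ligand ⇌ idle complex (K = 3110 M⁻¹, k = 105 M⁻¹ min⁻¹)

In the flask at 2.00 h, free catalyst entered catalyst intermediate, the resting state of the round, 34 times as fast as it entered idle complex by the forward step alone, yet idle complex already held 36.2% of the catalyst against 50.5% in catalyst intermediate. Divided by the load factor, the rate factor came to 0.914 at the lower charge and 1.13 at the doubled charge, and at 10% conversion catalyst intermediate held 53.8% of the catalyst at the lower charge against 58.9% in the flask.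

The runs are simulated for substances that don't exist.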